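**Retrosynthetic overview**
- Bulbocodin C is reached from a tri-O-benzyl benzophenone by reducing the diaryl C=O to CH2 and then removing the three benzyl ethers; the aroyl group is the latent C2 4-hydroxybenzyl group.
- Ring A, the only ring built, is disconnected at C2–C3 and C6–C1 by an Alder–Rickert sequence (Diels–Alder addition, then loss of ethene) into a 1-methoxy-3-silyloxycyclohexa-1,3-diene and an aryl ynone.
- The strategy rests on one feature of ring A: the C3(OMe)–C4(CH2Ar)–C5(OH) triad is the O–C–O unit of 2-(4-benzyloxybenzyl)cyclohexane-1,3-dione. Its methyl enol ether differentiates the two oxygens, and C6–H is the free diene terminus.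
- The diene comes from cyclohexane-1,3-dione and 4-benzyloxybenzaldehyde by reductive benzylation, O-methylation and kinetic silyl dienol ether formation.
- The ynone comes from 3-benzyloxybenzyl bromide, 1-(trimethylsilyl)propyne and 4-benzyloxybenzoyl chloride by propargylation, desilylation and acyl Sonogashira coupling.

Key step: step 7

Assumption: compounds 8, 9 and 13 are taken as purchasable; the target is achiral, and the chiral intermediates 15 and 18 are racemic, which has no consequence.

**Step 1**
Reactants: 1 cyclohexane-1,3-dione; 2 4-benzyloxybenzaldehyde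
Product: 4 2-(4-benzyloxybenzyl)cyclohexane-1,3-dione, via arylidene dione 3 (not isolated)
Conditions: Hantzsch ester (diethyl 2,6-dimethyl-1,4-dihydropyridine-3,5-dicarboxylate, 1.1 equiv), L-proline (20 mol %), CH2Cl2, rt
Reagents that add atoms: none
Why: Proline-catalysed Knoevenagel condensation gives the highly electrophilic arylidene dione 3, which should accept hydride from the Hantzsch ester by conjugate transfer faster than it adds a second dione, so this three-component organocatalytic reductive alkylation should give the mono-C-benzylated dione.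

**Step 2**
Reactants: 4 2-(4-benzyloxybenzyl)cyclohexane-1,3-dione
Product: 5 2-(4-benzyloxybenzyl)-3-methoxycyclohex-2-en-1-one
Conditions: Me2SO4, K2CO3, acetone, reflux
Reagents that add atoms: dimethyl sulfate, COS(=O)(=O)OC
Why: O-alkylation of the potassium enolate of a 2-substituted cyclic 1,3-dione with the hard electrophile dimethyl sulfate should give the vinylogous ester, and the symmetry of 4 allows only one enol ether.

**Step 3**
Reactants: 5 2-(4-benzyloxybenzyl)-3-methoxycyclohex-2-en-1-one
Product: 7 2-(4-benzyloxybenzyl)-1-methoxy-3-(trimethylsilyloxy)cyclohexa-1,3-diene, via lithium dienolate 6 (not isolated)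
Conditions: LiN(i-Pr)2 (commercial solution), THF, −78 °C; Me3SiCl, −78 °C to rt; pentane, filtration, used crude
Reagents that add atoms: chlorotrimethylsilane, C[Si](C)(C)Cl
Why: Kinetic deprotonation of a vinylogous ester with a lithium amide occurs at the alpha-prime CH2 (Stork–Danheiser-type enolate formation), and O-silylation of the cross-conjugated dienolate 6 should give the 1-methoxy-3-silyloxy diene and not the linear isomer.

**Step 4**
Reactants: 8 3-benzyloxybenzyl bromide; 9 1-(trimethylsilyl)propyne
Product: 11 [4-(3-benzyloxyphenyl)but-1-yn-1-yl]trimethylsilane, via lithiated silylpropyne 10 (not isolated)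
Conditions: n-BuLi, THF, −78 to −20 °C (on 9); then 8, −78 °C to rt
Reagents that add atoms: none
Why: Propargylic lithiation of 1-(trimethylsilyl)propyne followed by SN2 alkylation with a benzylic bromide is a standard three-carbon homologation, and the silyl group should direct reaction through the propargylic carbon so that the acetylene, not the allene, is formed.

**Step 5**
Reactants: 11 [4-(3-benzyloxyphenyl)but-1-yn-1-yl]trimethylsilane
Product: 12 1-benzyloxy-3-(but-3-yn-1-yl)benzene
Conditions: K2CO3 (cat.), MeOH, rt
Reagents that add atoms: none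
Why: Methoxide-mediated protodesilylation of an alkynylsilane should be clean and leaves the benzyl ether untouched.

**Step 6**
Reactants: 12 1-benzyloxy-3-(but-3-yn-1-yl)benzene; 13 4-benzyloxybenzoyl chloride
Product: 14 1-(4-benzyloxyphenyl)-5-(3-benzyloxyphenyl)pent-2-yn-1-one
Conditions: PdCl2(PPh3)2 (2 mol %), CuI (4 mol %), Et3N (1.5 equiv), THF, rt
Reagents that add atoms: none
Why: Acyl Sonogashira coupling (oxidative addition of the aroyl chloride to zerovalent palladium, transmetalation from the copper acetylide, reductive elimination) should give the aryl ynone directly at room temperature without decarbonylation.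

**Step 7**
Reactants: 7 2-(4-benzyloxybenzyl)-1-methoxy-3-(trimethylsilyloxy)cyclohexa-1,3-diene (about 2 equiv); 14 1-(4-benzyloxyphenyl)-5-(3-benzyloxyphenyl)pent-2-yn-1-one
Product: 17 [3-(4-benzyloxybenzyl)-6-[2-(3-benzyloxyphenyl)ethyl]-4-hydroxy-2-methoxyphenyl](4-benzyloxyphenyl)methanone, via bicyclo[2.2.2]octadiene adduct 15 (not isolated), via aryl trimethylsilyl ether 16 (not isolated)
Conditions: degassed o-xylene, sealed tube, 160 °C; then 1 M HCl, THF, rt
Reagents that add atoms: none
Why: The electron-rich diene 7 should add thermally to the aroyl-activated alkyne of 14 in a concerted, asynchronous (4+2) cycloaddition to give the bicyclo[2.2.2]octa-2,5-diene 15, which at the same temperature loses its CH2–CH2 bridge as ethene by retro-(4+2) reaction to give the aryl silyl ether 16, hydrolysed to phenol 17 on acid work-up. This is the Alder–Rickert reaction, established for 1-alkoxy-3-silyloxycyclohexa-1,3-dienes with acetylenic ketones and esters. Ring A is closed by intermolecular (4+2) cycloaddition, which forms the C(OMe)–C(aroyl) and C(H)–C(chain) bonds together, and is made aromatic by the cycloreversion. No stereocentre remains in 17, because the two bridgehead centres of racemic 15 are destroyed on aromatisation. The step needs regioselectivity: both oxygen donors place the largest HOMO coefficient on the unsubstituted CH terminus of 7, which bonds to the ynone beta carbon (largest LUMO coefficient), so the methoxy-bearing terminus joins the aroyl-bearing alpha carbon and the methoxy group stays on the arene. Ethene loss and aromatisation make the sequence irreversible, and the excess of 7 should compensate for its thermal 1,5-hydrogen shift.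

**Step 8**
Reactants: 17 [3-(4-benzyloxybenzyl)-6-[2-(3-benzyloxyphenyl)ethyl]-4-hydroxy-2-methoxyphenyl](4-benzyloxyphenyl)methanone
Product: 19 2,4-bis(4-benzyloxybenzyl)-5-[2-(3-benzyloxyphenyl)ethyl]-3-methoxyphenol, via diarylmethanol 18 (not isolated)
Conditions: Et3SiH (4 equiv), CF3CO2H (10 equiv), CH2Cl2, 0 °C to rt
Reagents that add atoms: none
Why: Ionic hydrogenation (Kursanov–Parnes reduction) should proceed by protonation of the ketone, hydride transfer from the silane to give carbinol 18, ionisation to a diarylmethyl cation stabilised by the para-hydroxy/ortho-methoxy ring and the para-benzyloxyphenyl ring, and a second hydride transfer, while aryl benzyl ethers tolerate dilute CF3CO2H at or below room temperature.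

**Step 9**
Reactants: 19 2,4-bis(4-benzyloxybenzyl)-5-[2-(3-benzyloxyphenyl)ethyl]-3-methoxyphenol
Product: 20 bulbocodin C, 2,4-bis(4-hydroxybenzyl)-5-[2-(3-hydroxyphenyl)ethyl]-3-methoxyphenol
Conditions: H2 (1 atm), 10% Pd/C, EtOAc–MeOH, rt
Reagents that add atoms: none
Why: Catalytic hydrogenolysis of the three aryl benzyl ethers over palladium on carbon should free the phenols, and the methyl ether, the diarylmethane CH2 groups and the bibenzyl chain are inert under these conditions.

**Compound list**
1 | cyclohexane-1,3-dione | O=C1CCCC(=O)C1 | starting material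
2 | 4-benzyloxybenzaldehyde | O=Cc1ccc(OCc2ccccc2)cc1 | starting material
3 | 2-(4-benzyloxybenzylidene)cyclohexane-1,3-dione | O=C1CCCC(=O)C1=Cc1ccc(OCc2ccccc2)cc1 | intermediate
4 | 2-(4-benzyloxybenzyl)cyclohexane-1,3-dione | O=C1CCCC(=O)C1Cc1ccc(OCc2ccccc2)cc1 | intermediate
5 | 2-(4-benzyloxybenzyl)-3-methoxycyclohex-2-en-1-one | COC1=C(Cc2ccc(OCc3ccccc3)cc2)C(=O)CCC1 | intermediate
6 | lithium 6-(4-benzyloxybenzyl)-5-methoxycyclohexa-1,5-dien-1-olate | [Li+].[O-]C1=CCCC(OC)=C1Cc1ccc(OCc2ccccc2)cc1 | intermediate
7 | 2-(4-benzyloxybenzyl)-1-methoxy-3-(trimethylsilyloxy)cyclohexa-1,3-diene | COC1=C(Cc2ccc(OCc3ccccc3)cc2)C(O[Si](C)(C)C)=CCC1 | intermediate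
8 | 3-benzyloxybenzyl bromide | BrCc1cccc(OCc2ccccc2)c1 | starting material
9 | 1-(trimethylsilyl)propyne | CC#C[Si](C)(C)C | starting material
10 | 3-lithio-1-(trimethylsilyl)propyne | [Li]CC#C[Si](C)(C)C | intermediate
11 | [4-(3-benzyloxyphenyl)but-1-yn-1-yl]trimethylsilane | C[Si](C)(C)C#CCCc1cccc(OCc2ccccc2)c1 | intermediate
12 | 1-benzyloxy-3-(but-3-yn-1-yl)benzene | C#CCCc1cccc(OCc2ccccc2)c1 | intermediate
13 | 4-benzyloxybenzoyl chloride | O=C(Cl)c1ccc(OCc2ccccc2)cc1 | starting material
14 | 1-(4-benzyloxyphenyl)-5-(3-benzyloxyphenyl)pent-2-yn-1-one | O=C(C#CCCc1cccc(OCc2ccccc2)c1)c1ccc(OCc2ccccc2)cc1 | intermediate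
15 | [6-(4-benzyloxybenzyl)-3-[2-(3-benzyloxyphenyl)ethyl]-1-methoxy-5-(trimethylsilyloxy)bicyclo[2.2.2]octa-2,5-dien-2-yl](4-benzyloxyphenyl)methanone, racemic | COC12CCC(C(O[Si](C)(C)C)=C1Cc1ccc(OCc3ccccc3)cc1)C(CCc1cccc(OCc3ccccc3)c1)=C2C(=O)c1ccc(OCc2ccccc2)cc1 | intermediate
16 | [3-(4-benzyloxybenzyl)-6-[2-(3-benzyloxyphenyl)ethyl]-2-methoxy-4-(trimethylsilyloxy)phenyl](4-benzyloxyphenyl)methanone | COc1c(Cc2ccc(OCc3ccccc3)cc2)c(O[Si](C)(C)C)cc(CCc2cccc(OCc3ccccc3)c2)c1C(=O)c1ccc(OCc2ccccc2)cc1 | intermediate
17 | [3-(4-benzyloxybenzyl)-6-[2-(3-benzyloxyphenyl)ethyl]-4-hydroxy-2-methoxyphenyl](4-benzyloxyphenyl)methanone | COc1c(Cc2ccc(OCc3ccccc3)cc2)c(O)cc(CCc2cccc(OCc3ccccc3)c2)c1C(=O)c1ccc(OCc2ccccc2)cc1 | intermediate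
18 | 2-(4-benzyloxybenzyl)-4-[(4-benzyloxyphenyl)(hydroxy)methyl]-5-[2-(3-benzyloxyphenyl)ethyl]-3-methoxyphenol, racemic | COc1c(Cc2ccc(OCc3ccccc3)cc2)c(O)cc(CCc2cccc(OCc3ccccc3)c2)c1C(O)c1ccc(OCc2ccccc2)cc1 | intermediate
19 | 2,4-bis(4-benzyloxybenzyl)-5-[2-(3-benzyloxyphenyl)ethyl]-3-methoxyphenol | COc1c(Cc2ccc(OCc3ccccc3)cc2)c(O)cc(CCc2cccc(OCc3ccccc3)c2)c1Cc1ccc(OCc2ccccc2)cc1 | intermediate
20 | bulbocodin C | COc1c(Cc2ccc(O)cc2)c(O)cc(CCc2cccc(O)c2)c1Cc1ccc(O)cc1 | target

**Step count**
Total steps: 9. Longest linear sequence: 6 (steps 1–3 then 7–9, or steps 4–6 then 7–9).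

**Steps most likely to fail**

Step 7. Both reacting termini are hindered (a tetrasubstituted diene and an internal ynone), so cycloaddition may be slower than thermal 1,5-hydrogen shift or adventitious hydrolysis of the silyl dienol ether, and the diene would be consumed before the adduct forms.
Fallback: it sets out from alkyne 12 and diene 7 and returns at carbinol 18, replacing the aroyl ynone by a smaller, more reactive ynal and installing the aryl group afterwards. Alkyne 12 is lithiated (n-BuLi, THF, −78 °C) and formylated with DMF, with an inverse quench into aqueous KH2PO4, to give 5-(3-benzyloxyphenyl)pent-2-ynal F1. Heating F1 with diene 7 in toluene at 110–130 °C should give the bicyclo[2.2.2]octadiene carbaldehyde F2. F2 should lose ethene to give the aryl trimethylsilyl ether aldehyde F3. Acid work-up (1 M HCl, THF) should give 3-(4-benzyloxybenzyl)-6-[2-(3-benzyloxyphenyl)ethyl]-4-hydroxy-2-methoxybenzaldehyde F4. Addition of 4-benzyloxyphenylmagnesium bromide (3 equiv, THF, 0 to 40 °C; the first equivalent is spent on the phenol) should give carbinol 18, which is carried to 19 under the conditions of step 8.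

Step 8. The protonated ketone is strongly stabilised, so hydride transfer may be slow and ipso-protonation of the electron-rich ring para to the hydroxyl may lead to protodeacylation, with slow acidolysis of benzyl ethers alongside.
Fallback: it sets out from ketone 17 and returns at target 20, replacing acid-mediated hydride transfer by aluminium hydride reduction and catalytic C–O hydrogenolysis. LiAlH4 (excess, THF, 0 °C to rt, cold neutral work-up) should give carbinol 18. H2 over 10% Pd/C in EtOAc–AcOH should then cleave the doubly benzylic C–OH bond together with the three benzyl ethers to give 20 directly. Any 19 formed in the hydride step via a quinone methide converges on the same product.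

Step 6. Triethylamine may isomerise the product ynone through its propargylic CH2 to the allenyl ketone, and copper-mediated alkyne homocoupling or hydrolysis of the acid chloride may compete.
Fallback: it sets out from alkyne 12 and aldehyde 2 and returns at ynone 14, using acetylide addition and oxidation instead of cross-coupling. Alkyne 12 is lithiated (n-BuLi, THF, −78 °C) and added to 4-benzyloxybenzaldehyde 2 to give racemic 1-(4-benzyloxyphenyl)-5-(3-benzyloxyphenyl)pent-2-yn-1-ol F5. Oxidation with MnO2 in CH2Cl2 at rt should give 14 under neutral conditions.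

**Further compounds**
F1 | step 7 | 5-(3-benzyloxyphenyl)pent-2-ynal | O=CC#CCCc1cccc(OCc2ccccc2)c1
F2 | step 7 | 6-(4-benzyloxybenzyl)-3-[2-(3-benzyloxyphenyl)ethyl]-1-methoxy-5-(trimethylsilyloxy)bicyclo[2.2.2]octa-2,5-diene-2-carbaldehyde, racemic | COC12CCC(C(O[Si](C)(C)C)=C1Cc1ccc(OCc3ccccc3)cc1)C(CCc1cccc(OCc3ccccc3)c1)=C2C=O
F3 | step 7 | 3-(4-benzyloxybenzyl)-6-[2-(3-benzyloxyphenyl)ethyl]-2-methoxy-4-(trimethylsilyloxy)benzaldehyde | COc1c(Cc2ccc(OCc3ccccc3)cc2)c(O[Si](C)(C)C)cc(CCc2cccc(OCc3ccccc3)c2)c1C=O
F4 | step 7 | 3-(4-benzyloxybenzyl)-6-[2-(3-benzyloxyphenyl)ethyl]-4-hydroxy-2-methoxybenzaldehyde | COc1c(Cc2ccc(OCc3ccccc3)cc2)c(O)cc(CCc2cccc(OCc3ccccc3)c2)c1C=O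
F0 | step 8 | none | none
F5 | step 6 | 1-(4-benzyloxyphenyl)-5-(3-benzyloxyphenyl)pent-2-yn-1-ol, racemic | OC(C#CCCc1cccc(OCc2ccccc2)c1)c1ccc(OCc2ccccc2)cc1
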